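The constants are made up; the run is a simulation.

To say what stands late in this flask I ask what end each molecule of partner meets, so after the charges and steps I follow one such molecule.

substrate 0.14 M; partner 0.168 M; initiator 9.1 mM; time 15 min

    initiator → 2 initiating radical (k1 = 0.00747 s⁻¹)
    substrate + initiating radical → capped initiator + first chain carrier (k2 = 88000 M⁻¹ s⁻¹)
    partner + first chain carrier → target + second chain carrier (k3 = 11300 M⁻¹ s⁻¹)
    substrate + second chain carrier → released group + first chain carrier (k4 = 9700 M⁻¹ s⁻¹)
    first chain carrier → ended carrier (k5 = 4.53 s⁻¹)
    2 first chain carrier → ended chains A (k6 = 2.6 × 10⁶ M⁻¹ s⁻¹)
    2 second chain carrier → ended chains B (k7 = 1 × 10⁶ M⁻¹ s⁻¹)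
    2 partner → self-condensation product (k8 = 0.0504 M⁻¹ s⁻¹)
    partner → decomposed reagent (k9 = 0.194 s⁻¹)

- percent here means substrate units held: one ended chains A counts as two
- a doubled species enters its step squared and goes two at a time
- the reaction counts as stopped when no species that holds the substrate changes by six tenths of a point or more over the second half of the time
- run time (flask): 15 min

- why nothing more happens at 15 min, or that something still does (all of the substrate has reacted / it is still moving / the partner has run out first)
- share of the substrate used up at 15 min
- target at 15 min, in percent of the substrate charged

One molecule of partner stands at a fork. It may decompose, with a lifetime of 5.15 s, or it may meet a first chain carrier and become target. I drop self-condensation, because at the full charge it claims the molecule at 0.0169 s⁻¹ against 0.194 s⁻¹ for decomposition.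

The wait for a carrier depends on how much carrier stands in the flask. Counted in fractions of the substrate charge, the initiator feeds radicals at 9.71 × 10⁻⁴ s⁻¹. I balance that against the first-order and the paired ending of first chain carrier and leave out the ending of second chain carrier, which errs high. The carrier then stands at 0.00335% of the substrate charge, so the partner meets it at 0.0531 s⁻¹, a wait of 18.8 s. Holding the initiator at its charge is fair, because both times are shorter than its half-life of 1.5 min.

From these two times I reckon the partner's chance, the share of it that meets a carrier before it decomposes, as the lifetime over lifetime plus wait, 21.5%. So I expect the partner, though charged above the substrate and with a lifetime far shorter than the run, to act as the limiting reagent, with target at 25.8% of the substrate charge.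

The forecast says the partner has run out first, with 35.5% used and target at 22.6%, lower than mine, starting from “The partner is lost first-order with a 5 s lifetime”. In the simulation of this flask the partner has run out first, with 35.4% used and target at 22.5%; partner left is 0%, substrate 65%.

In this flask at 15.0 min the decomposed reagent holds 77.9% of the partner charge and the target 18.7% of it, a ratio of 4.15 where my two rates give 3.65. Carried to the neighbour flask charged with 0.10 M of partner, the chance gives 15.3% of the substrate charge as target, and that flask holds 14.3%.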